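**Retrosynthetic overview**
1. Target 26 ⇐ tris-TBS ether 25. The butenolide is the only ring made in the route and is formed last, by making the C–C bond between the lactone carbinol carbon and the ring carbon that bears CH2OH: an enantioenriched α-lithio carbamate 21 (α-oxy carbanion) is joined to the β-carbon of β-boryl acrylate 20 by a 1,2-metallate shift, then oxidation and lactonisation.
2. Carbamate 15 ⇐ Z-selective Wittig reaction of α-silyloxy ketone 11 with ylide 14.
3. Ketone 11 ⇐ Grignard reagent of homoallylic bromide 7 + aldehyde 8, oxidised in the same flask.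
4. Bromide 7 ⇐ dihydro-β-ionone 1 (the cyclohexene ring is bought): cyclopropyl Grignard addition, ring allylic oxidation, Julia rearrangement (E-alkene), CBS reduction ((S)-carbinol), silylation.
5. Boronate 20 ⇐ propargyl silyl ether 16 by acylation, hydroiodination and borylation.

Assumption: the SMILES is read as (S) at the ring carbinol, (S) at the lactone carbon, E at the methyl-bearing alkene and Z at the hydroxymethyl-bearing alkene; both sparteine enantiomers are taken as purchasable.

**Route**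

Step 1
Reactants: 1 dihydro-β-ionone; 2 cyclopropylmagnesium bromide
Product: 3 2-cyclopropyl-4-(2,6,6-trimethylcyclohex-1-en-1-yl)butan-2-ol (racemic)
Conditions: 2 (1.3 equiv), THF, 0 °C to rt; aq NH4Cl
Reagents that add atoms: none
Why: Grignard 1,2-addition to the unhindered methyl ketone; the new carbinol centre is racemic and is destroyed in step 3.

Step 2
Reactants: 3
Product: 4 3-(3-cyclopropyl-3-hydroxybutyl)-2,4,4-trimethylcyclohex-2-en-1-one (racemic)
Conditions: t-BuOOH (70% aq, 5 equiv), Rh2(C6H10NO)4 (dirhodium tetracaprolactamate, 1 mol%), K2CO3 (0.5 equiv), CH2Cl2, rt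
Reagents that add atoms: tert-butyl hydroperoxide CC(C)(C)OO
Why: Peroxyl-radical allylic C–H oxidation (Doyle-type) is expected to go at the ring CH2 next to the tetrasubstituted alkene, the side-chain allylic CH2 being shielded by the gem-dimethyl group, while the tertiary alcohol and cyclopropane are inert.

Step 3
Reactants: 4
Product: 5 3-[(3E)-6-bromo-3-methylhex-3-en-1-yl]-2,4,4-trimethylcyclohex-2-en-1-one
Conditions: 48% aq HBr, 0 °C, 20 min; E isomer isolated on AgNO3-impregnated silica
Reagents that add atoms: hydrogen bromide Br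
Why: Julia olefin synthesis: the tertiary cyclopropylcarbinyl cation is opened by bromide at a ring CH2 to give the homoallylic bromide, E favoured about 4:1 because the longer chain avoids the cyclopropane in the opening transition state, and the enone keeps the ring alkene out of cation–olefin cyclisation.

Step 4
Reactants: 5
Product: 6 (1S)-3-[(3E)-6-bromo-3-methylhex-3-en-1-yl]-2,4,4-trimethylcyclohex-2-en-1-ol
Conditions: (R)-2-methyl-CBS-oxazaborolidine (20 mol%), catecholborane (1.8 equiv), PhMe, −78 °C; aq NaHCO3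
Reagents that add atoms: none
Why: Corey–Bakshi–Shibata reduction: the (R)-catalyst binds the ketone with the α-methyl alkenyl side as the large group and delivers hydride to the face that gives the (S)-allylic alcohol, without touching the bromide or the isolated alkene.

Step 5
Reactants: 6
Product: 7 tert-butyl{[(1S)-3-[(3E)-6-bromo-3-methylhex-3-en-1-yl]-2,4,4-trimethylcyclohex-2-en-1-yl]oxy}dimethylsilane
Conditions: TBSOTf (1.2 equiv), 2,6-lutidine (2 equiv), CH2Cl2, −78 to 0 °C
Reagents that add atoms: tert-butyldimethylsilyl triflate CC(C)(C)[Si](C)(C)OS(=O)(=O)C(F)(F)F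
Why: Silyl ether formation with a non-nucleophilic base leaves the primary bromide untouched and masks the alcohol for the organometallic steps.

Step 6
Reactants: 7; 8 (tert-butyldimethylsilyloxy)acetaldehyde
Product: 11 (5E)-1-[(tert-butyldimethylsilyl)oxy]-6-methyl-8-[(3S)-3-[(tert-butyldimethylsilyl)oxy]-2,6,6-trimethylcyclohex-1-en-1-yl]oct-5-en-2-one, via homoallylic Grignard reagent 9 (not isolated), via bromomagnesium alkoxide 10 (not isolated)
Conditions: Mg, THF, rt; 8, −78 to 0 °C; 1,1'-(azodicarbonyl)dipiperidine (1.2 equiv), 0 °C to rt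
Reagents that add atoms: none
Why: Grignard addition to the aldehyde followed by Mukaiyama oxidation of the magnesium alkoxide (hydride transfer to the azo compound) gives the α-silyloxy ketone in one flask; the E-alkene survives because ring closure of this homoallylic Grignard reagent to a tertiary cyclopropylcarbinyl species is slow.

Step 7
Reactants: 12 (3-hydroxypropyl)triphenylphosphonium bromide
Product: 13 {3-[(diisopropylcarbamoyl)oxy]propyl}triphenylphosphonium bromide
Conditions: i-Pr2NC(O)Cl (1.3 equiv), Et3N (1.5 equiv), DMAP (cat.), CH2Cl2, reflux; wash with aq NaBr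
Reagents that add atoms: N,N-diisopropylcarbamoyl chloride CC(C)N(C(C)C)C(Cl)=O
Why: O-carbamoylation of the primary alcohol; the amine base is too weak to form the ylide.

Step 8
Reactants: 11; 13
Product: 15 (3Z,7E)-4-{[(tert-butyldimethylsilyl)oxy]methyl}-8-methyl-10-[(3S)-3-[(tert-butyldimethylsilyl)oxy]-2,6,6-trimethylcyclohex-1-en-1-yl]deca-3,7-dien-1-yl N,N-diisopropylcarbamate, via phosphorus ylide 14 (not isolated)
Conditions: 13, KN(SiMe3)2 (1.0 equiv), THF, 0 °C; 11, THF/HMPA, −78 °C to rt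
Reagents that add atoms: none
Why: Wittig olefination of an α-alkoxy ketone with a salt-free unstabilised ylide (Still's Z-selective variant) places the silyloxymethyl group cis to the new chain, and the hindered carbamate is not attacked by the ylide.

Step 9
Reactants: 16 tert-butyldimethyl(prop-2-yn-1-yloxy)silane
Product: 18 tert-butyl 4-[(tert-butyldimethylsilyl)oxy]but-2-ynoate, via lithium acetylide 17 (not isolated)
Conditions: n-BuLi (1.05 equiv), THF, −78 °C; Boc2O, −78 °C to rt
Reagents that add atoms: di-tert-butyl dicarbonate CC(C)(C)OC(=O)OC(=O)OC(C)(C)C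
Why: Acylation of the lithium acetylide with the dicarbonate gives the tert-butyl ynoate directly.

Step 10
Reactants: 18
Product: 19 tert-butyl (2Z)-4-[(tert-butyldimethylsilyl)oxy]-3-iodobut-2-enoate (iodine cis to the ester)
Conditions: NaI (1.5 equiv), AcOH (2 equiv), MeCN, 80 °C
Reagents that add atoms: sodium iodide [Na+].[I-]
Why: Conjugate hydroiodination: iodide adds to the β-carbon and the allenoate is protonated anti, which gives the Z-β-iodo enoate.

Step 11
Reactants: 19
Product: 20 tert-butyl (2E)-4-[(tert-butyldimethylsilyl)oxy]-3-(4,4,5,5-tetramethyl-1,3,2-dioxaborolan-2-yl)but-2-enoate (boron cis to the ester)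
Conditions: B2pin2 (1.1 equiv), PdCl2(PPh3)2 (3 mol%), PPh3 (6 mol%), KOPh (1.5 equiv), PhMe, 50 °C
Reagents that add atoms: bis(pinacolato)diboron CC1(C)OB(OC1(C)C)B1OC(C)(C)C(C)(C)O1
Why: Miyaura borylation of the alkenyl iodide goes with retention of alkene geometry, so boron ends up cis to the ester as the later lactonisation requires.

Step 12
Reactants: 15; 20
Product: 25 (5S)-4-{[(tert-butyldimethylsilyl)oxy]methyl}-5-{(2Z,6E)-3-{[(tert-butyldimethylsilyl)oxy]methyl}-7-methyl-9-[(3S)-3-[(tert-butyldimethylsilyl)oxy]-2,6,6-trimethylcyclohex-1-en-1-yl]nona-2,6-dien-1-yl}furan-2(5H)-one, via lithiated carbamate 21 (not isolated), via boronate complex 22 (not isolated), via allylic boronic ester 23 (not isolated), via hydroxy ester 24 (not isolated)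
Conditions: s-BuLi (1.3 equiv), (+)-sparteine (1.3 equiv), Et2O, −78 °C, 5 h; 20 (1.5 equiv), −78 °C, 1 h; MgBr2·OEt2, −78 °C to reflux, 12 h; NaBO3·4H2O, THF/H2O, rt; PPTS (cat.), PhMe, 60 °C
Reagents that add atoms: sodium perborate tetrahydrate [Na+].[Na+].O[B-]1(O)OO[B-](O)(O)OO1.O.O.O.O.O.O
Why: Proposed new method: Hoppe deprotonation with s-BuLi/(+)-sparteine removes the pro-R hydrogen to give the configurationally stable (R)-α-lithio carbamate (a carbinol-carbon nucleophile), which adds to boron of 20 with retention; anti-periplanar 1,2-migration of the alkenyl group then displaces the carbamate with inversion, joining two carbons that are both normally electrophilic (aldehyde-level carbon and enoate β-carbon) and setting the (S)-centre, and stereoretentive C–B oxidation and lactonisation onto the cis ester close the butenolide; the closest known reaction type is the Aggarwal lithiation–borylation (Matteson-type homologation) of Hoppe carbamates with alkenyl pinacol boronates, the untested element being an electron-poor β-boryl acrylate as the migrating group.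

Step 13
Reactants: 25
Product: 26 (5S)-4-(hydroxymethyl)-5-{(2Z,6E)-3-(hydroxymethyl)-7-methyl-9-[(3S)-3-hydroxy-2,6,6-trimethylcyclohex-1-en-1-yl]nona-2,6-dien-1-yl}furan-2(5H)-one
Conditions: HF·pyridine, pyridine, THF, 0 °C to rt
Reagents that add atoms: none
Why: Fluoride-driven cleavage of all three silyl ethers under buffered, near-neutral conditions spares the base-labile lactone stereocentre and the acid-labile allylic alcohol.

**Compound list**
1 | dihydro-β-ionone (4-(2,6,6-trimethylcyclohex-1-en-1-yl)butan-2-one) | CC1=C(CCC(C)=O)C(C)(C)CCC1 | starting material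
2 | cyclopropylmagnesium bromide | Br[Mg]C1CC1 | starting material
3 | 2-cyclopropyl-4-(2,6,6-trimethylcyclohex-1-en-1-yl)butan-2-ol (racemic) | CC1=C(CCC(C)(O)C2CC2)C(C)(C)CCC1 | intermediate
4 | 3-(3-cyclopropyl-3-hydroxybutyl)-2,4,4-trimethylcyclohex-2-en-1-one (racemic) | CC1=C(CCC(C)(O)C2CC2)C(C)(C)CCC1=O | intermediate
5 | 3-[(3E)-6-bromo-3-methylhex-3-en-1-yl]-2,4,4-trimethylcyclohex-2-en-1-one | CC1=C(CC/C(C)=C/CCBr)C(C)(C)CCC1=O | intermediate
6 | (1S)-3-[(3E)-6-bromo-3-methylhex-3-en-1-yl]-2,4,4-trimethylcyclohex-2-en-1-ol | CC1=C(CC/C(C)=C/CCBr)C(C)(C)CC[C@@H]1O | intermediate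
7 | TBS ether of 6 | CC1=C(CC/C(C)=C/CCBr)C(C)(C)CC[C@@H]1O[Si](C)(C)C(C)(C)C | intermediate
8 | (tert-butyldimethylsilyloxy)acetaldehyde | O=CCO[Si](C)(C)C(C)(C)C | starting material
9 | homoallylic Grignard reagent from 7 | CC1=C(CC/C(C)=C/CC[Mg]Br)C(C)(C)CC[C@@H]1O[Si](C)(C)C(C)(C)C | intermediate
10 | bromomagnesium alkoxide from 9 and 8 (both carbinol epimers) | CC1=C(CC/C(C)=C/CCC(O[Mg]Br)CO[Si](C)(C)C(C)(C)C)C(C)(C)CC[C@@H]1O[Si](C)(C)C(C)(C)C | intermediate
11 | (5E)-1-(TBS-oxy)-6-methyl-8-[(3S)-3-(TBS-oxy)-2,6,6-trimethylcyclohex-1-en-1-yl]oct-5-en-2-one | CC1=C(CC/C(C)=C/CCC(=O)CO[Si](C)(C)C(C)(C)C)C(C)(C)CC[C@@H]1O[Si](C)(C)C(C)(C)C | intermediate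
12 | (3-hydroxypropyl)triphenylphosphonium bromide | OCCC[P+](c1ccccc1)(c1ccccc1)c1ccccc1.[Br-] | starting material
13 | {3-[(diisopropylcarbamoyl)oxy]propyl}triphenylphosphonium bromide | CC(C)N(C(C)C)C(=O)OCCC[P+](c1ccccc1)(c1ccccc1)c1ccccc1.[Br-] | intermediate
14 | ylide of 13 | CC(C)N(C(C)C)C(=O)OCCC=P(c1ccccc1)(c1ccccc1)c1ccccc1 | intermediate
15 | (3Z,7E)-4-[(TBS-oxy)methyl]-8-methyl-10-[(3S)-3-(TBS-oxy)-2,6,6-trimethylcyclohex-1-en-1-yl]deca-3,7-dien-1-yl N,N-diisopropylcarbamate | CC1=C(CC/C(C)=C/CC/C(=C/CCOC(=O)N(C(C)C)C(C)C)CO[Si](C)(C)C(C)(C)C)C(C)(C)CC[C@@H]1O[Si](C)(C)C(C)(C)C | intermediate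
16 | tert-butyldimethyl(prop-2-yn-1-yloxy)silane | C#CCO[Si](C)(C)C(C)(C)C | starting material
17 | lithium acetylide of 16 | [Li]C#CCO[Si](C)(C)C(C)(C)C | intermediate
18 | tert-butyl 4-(TBS-oxy)but-2-ynoate | CC(C)(C)OC(=O)C#CCO[Si](C)(C)C(C)(C)C | intermediate
19 | tert-butyl (2Z)-4-(TBS-oxy)-3-iodobut-2-enoate | CC(C)(C)OC(=O)/C=C(\I)CO[Si](C)(C)C(C)(C)C | intermediate
20 | tert-butyl (2E)-4-(TBS-oxy)-3-(pinacolboryl)but-2-enoate | CC(C)(C)OC(=O)/C=C(\B1OC(C)(C)C(C)(C)O1)CO[Si](C)(C)C(C)(C)C | intermediate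
21 | (R)-α-lithio carbamate from 15 (sparteine complex) | CC1=C(CC/C(C)=C/CC/C(=C/C[C@@H]([Li])OC(=O)N(C(C)C)C(C)C)CO[Si](C)(C)C(C)(C)C)C(C)(C)CC[C@@H]1O[Si](C)(C)C(C)(C)C | intermediate
22 | lithium boronate complex of 21 and 20, (R) at the carbamate carbon | CC1=C(CC/C(C)=C/CC/C(=C/C[C@H](OC(=O)N(C(C)C)C(C)C)[B-]2(OC(C)(C)C(C)(C)O2)/C(CO[Si](C)(C)C(C)(C)C)=C\C(=O)OC(C)(C)C)CO[Si](C)(C)C(C)(C)C)C(C)(C)CC[C@@H]1O[Si](C)(C)C(C)(C)C.[Li+] | intermediate
23 | (S)-allylic pinacol boronic ester after 1,2-shift | CC1=C(CC/C(C)=C/CC/C(=C/C[C@H](B2OC(C)(C)C(C)(C)O2)/C(CO[Si](C)(C)C(C)(C)C)=C\C(=O)OC(C)(C)C)CO[Si](C)(C)C(C)(C)C)C(C)(C)CC[C@@H]1O[Si](C)(C)C(C)(C)C | intermediate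
24 | tert-butyl (2Z,4S)-4-hydroxy enoate (hydroxyl carbon cis to the ester) | CC1=C(CC/C(C)=C/CC/C(=C/C[C@H](O)/C(CO[Si](C)(C)C(C)(C)C)=C\C(=O)OC(C)(C)C)CO[Si](C)(C)C(C)(C)C)C(C)(C)CC[C@@H]1O[Si](C)(C)C(C)(C)C | intermediate
25 | tris-TBS ether of the target, (5S) butenolide | CC1=C(CC/C(C)=C/CC/C(=C/C[C@@H]2OC(=O)C=C2CO[Si](C)(C)C(C)(C)C)CO[Si](C)(C)C(C)(C)C)C(C)(C)CC[C@@H]1O[Si](C)(C)C(C)(C)C | intermediate
26 | CNP0330392.1 | CC1=C(CC/C(C)=C/CC/C(=C/C[C@@H]2OC(=O)C=C2CO)CO)C(C)(C)CC[C@@H]1O | target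

**Totals**
Total steps: 13. Longest linear sequence: 9 (steps 1, 2, 3, 4, 5, 6, 8, 12, 13).

**Steps most likely to fail, with fallbacks**

Step 12. The electron-poor β-boryl acrylate may migrate slowly, or its ester or γ-hydrogens may be attacked by the lithiated carbamate. The fallback sets out from ketone 11 and comes back at hydroxy ester 24. Ketone 11 is olefinated under the step 8 conditions with the ylide of commercial [2-(1,3-dioxolan-2-yl)ethyl]triphenylphosphonium bromide to give the Z-alkenyl dioxolane F1. Mild acetal cleavage (TMSOTf, 2,6-lutidine, then water) gives the β,γ-unsaturated aldehyde F2, which is used at once. An asymmetric Nozaki–Hiyama–Kishi coupling of F2 with iodo enoate 19 (CrCl2, NiCl2 cat., Kishi-type chiral sulfonamide ligand, MeCN) then adds the β-chromio acrylate to the aldehyde, so the reversed polarity now sits on the acrylate carbon. The ligand enantiomer that gives the (S)-carbinol would have to be found by a test run. The product is 24, which is lactonised and carried on as before.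

Step 2. Oxidation may also occur at the side-chain allylic CH2. The fallback sets out from Grignard reagent 2 and comes back at 4. Commercial β-ionone, in which that CH2 is vinylic, is oxidised with the step 2 reagents to 4-oxo-β-ionone F3. Conjugate reduction of the side-chain enone alone with [(Ph3P)CuH]6 in PhMe gives 4-oxo-7,8-dihydro-β-ionone F4. Compound 2 (1.0 equiv, THF, −78 °C) then adds to the saturated methyl ketone in preference to the hindered, conjugated ring ketone to give 4.

Step 3. The E/Z ratio is only about 4:1 and the isomers may not separate. The fallback sets out from 1 and comes back at 7. Ketone 1 is converted in one flask (LiN(iPr)2; ClP(O)(OEt)2; LiN(iPr)2) through the kinetic enol phosphate F5 into the terminal alkyne F6. Ring oxidation as in step 2 gives enone F7, reduction as in step 4 gives the (S)-alcohol F8, and silylation as in step 5 gives silyl ether F9. Zirconium-catalysed syn methylalumination (AlMe3, Cp2ZrCl2, CH2Cl2), then n-BuLi and ethylene oxide, gives the E homoallylic alcohol F10 with the alkene geometry fixed by the carbometalation. CBr4/PPh3 converts F10 into bromide 7.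

**Further compounds**
F1 | step 12 | Z-alkenyl dioxolane from 11 | CC1=C(CC/C(C)=C/CC/C(=C/CC2OCCO2)CO[Si](C)(C)C(C)(C)C)C(C)(C)CC[C@@H]1O[Si](C)(C)C(C)(C)C
F2 | step 12 | β,γ-unsaturated aldehyde from F1 | CC1=C(CC/C(C)=C/CC/C(=C/CC=O)CO[Si](C)(C)C(C)(C)C)C(C)(C)CC[C@@H]1O[Si](C)(C)C(C)(C)C
F3 | step 2 | 4-oxo-β-ionone | CC1=C(/C=C/C(C)=O)C(C)(C)CCC1=O
F4 | step 2 | 4-oxo-7,8-dihydro-β-ionone | CC1=C(CCC(C)=O)C(C)(C)CCC1=O
F5 | step 3 | diethyl enol phosphate of 1 | CC1=C(CCC(=C)OP(=O)(OCC)OCC)C(C)(C)CCC1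
F6 | step 3 | 2-(but-3-yn-1-yl)-1,3,3-trimethylcyclohex-1-ene | CC1=C(CCC#C)C(C)(C)CCC1
F7 | step 3 | 3-(but-3-yn-1-yl)-2,4,4-trimethylcyclohex-2-en-1-one | CC1=C(CCC#C)C(C)(C)CCC1=O
F8 | step 3 | (1S)-3-(but-3-yn-1-yl)-2,4,4-trimethylcyclohex-2-en-1-ol | CC1=C(CCC#C)C(C)(C)CC[C@@H]1O
F9 | step 3 | TBS ether of F8 | CC1=C(CCC#C)C(C)(C)CC[C@@H]1O[Si](C)(C)C(C)(C)C
F10 | step 3 | (3E)-4-methyl-6-[(3S)-3-(TBS-oxy)-2,6,6-trimethylcyclohex-1-en-1-yl]hex-3-en-1-ol | CC1=C(CC/C(C)=C/CCO)C(C)(C)CC[C@@H]1O[Si](C)(C)C(C)(C)C
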